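**Plan**

Rings: A = cyclohexene (closed last), B = methylenecyclohexane, C = spiro δ-lactone (O1, C2=O, C3, C4, spiro C5, C6Me2), D = spiro furan-2,4-dione.
Retrosynthesis: ring A is cut between its methyl-bearing olefinic carbon and C5 of ring C (intramolecular Heck), then at CH2–C5 (B-alkyl Suzuki–Miyaura with an iodolactone); ring B at C(=CH2)–C(spiro, ring D) (Conia-ene); ring D by Dieckmann; the open chain between the angular-methyl carbon and the future ring-fusion olefinic carbon (Ireland–Claisen).
Forward order: open chain, ring D, ring B, attachment of preformed ring C, ring A last; the building blocks are a β-keto ester/acrolein adduct, a C6 allylic alcohol, an iodolactone and methyl (R)-lactate.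
Enabling feature: C5 of ring C lies β,γ to the lactone carbonyl and bears no hydrogen, so a C4=C5 olefin can take up the alkenylpalladium of the tetrasubstituted ring A olefin carbon in a 6-exo mode and can only eliminate toward C3. One event gives ring A, the spiro centre and the C3=C4 enoate.
Stereochemistry: acid-bearing quaternary carbon by cinchona-catalysed Michael addition; angular-methyl carbon by chiral-boron Ireland–Claisen; ring D methine from methyl (R)-lactate; spiro carbon of ring D by Conia-ene attack anti to that methyl; spiro C5 by the chair-like Heck transition state.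

Key step: step 16

Assumption: the sense of induction of the cinchona catalyst (step 1) and of the chiral boron controller (step 6) is taken to be the one drawn; the pseudo-enantiomeric catalyst or the antipodal controller would serve if the opposite sense is found.

**Route**

Step 1
Reactants: 1 tert-butyl 2-methyl-3-oxobutanoate; 2 acrolein
Product: 3 tert-butyl (R)-2-acetyl-2-methyl-5-oxopentanoate
Conditions: 9-O-(9-phenanthryl)cupreidine (10 mol %), CH2Cl2, −24 °C
Reagents that add atoms: none
Why: Cinchona-alkaloid-catalysed Michael addition of an α-substituted β-keto ester to an enal; the bifunctional catalyst (quinuclidine base, 6'-OH hydrogen bond) should direct acrolein to one face of the enol and so set the quaternary carbon.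

Step 2
Reactants: 3 tert-butyl (R)-2-acetyl-2-methyl-5-oxopentanoate
Product: 4 (R)-4-acetyl-5-tert-butoxy-4-methyl-5-oxopentanoic acid
Conditions: NaClO2, NaH2PO4, 2-methylbut-2-ene, t-BuOH/H2O, 0 °C to rt
Reagents that add atoms: sodium chlorite, [Na+].[O-]Cl=O
Why: Pinnick oxidation is selective for the aldehyde and should leave the ketone, the tert-butyl ester and the non-enolisable quaternary centre untouched.

Step 3
Reactants: 4 (R)-4-acetyl-5-tert-butoxy-4-methyl-5-oxopentanoic acid
Product: 6 (R)-4-(tert-butoxycarbonyl)-4-methylhex-5-ynoic acid, via enol triflate 5 (not isolated)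
Conditions: LiN(iPr)2 (2.2 equiv), THF, −78 °C; PhNTf2, to 0 °C; then LiN(iPr)2 (2.5 equiv), −78 to 0 °C; aq HCl
Reagents that add atoms: N-phenylbis(trifluoromethanesulfonimide), O=S(=O)(N(c1ccccc1)S(=O)(=O)C(F)(F)F)C(F)(F)F (its CF3SO2 group is carried by 5 only); lithium diisopropylamide, [Li]N(C(C)C)C(C)C (lithium carried by 5 only)
Why: Ketone-to-alkyne conversion via the kinetic enol triflate (only the acetyl CH3 can enolise) followed by base-induced elimination; the carboxylate is inert and the quaternary centre bears no hydrogen.

Step 4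
Reactants: 7 4-(tert-butyldimethylsilyloxy)but-1-yne
Product: 9 (E)-5-(tert-butyldimethylsilyloxy)-3-methylpent-2-en-1-ol, via alkenylalane 8 (not isolated)
Conditions: AlMe3, Cp2ZrCl2 (20 mol %), CH2Cl2, 0 °C to rt; then (CH2O)n, THF; aq work-up
Reagents that add atoms: trimethylaluminium, C[Al](C)C; formaldehyde (as paraformaldehyde), C=O
Why: Zirconium-catalysed syn-methylalumination of the terminal alkyne and hydroxymethylation of the alkenylalane; the syn addition fixes the E geometry.

Step 5
Reactants: 6 (R)-4-(tert-butoxycarbonyl)-4-methylhex-5-ynoic acid; 9 (E)-5-(tert-butyldimethylsilyloxy)-3-methylpent-2-en-1-ol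
Product: 10 1-tert-butyl 5-[(E)-5-(tert-butyldimethylsilyloxy)-3-methylpent-2-enyl] (R)-2-ethynyl-2-methylpentanedioate
Conditions: DCC, DMAP (cat.), CH2Cl2, 0 °C to rt
Reagents that add atoms: none
Why: Steglich esterification of a primary allylic alcohol under neutral conditions; no stereocentre is involved.

Step 6
Reactants: 10 the allylic ester
Product: 11 2-[(2R)-2-(tert-butoxycarbonyl)-2-methylbut-3-ynyl]-3-[2-(tert-butyldimethylsilyloxy)ethyl]-3-methylpent-4-enoic acid (3S; C-2 of no consequence)
Conditions: (R,R)-2-bromo-4,5-diphenyl-1,3-bis[3,5-bis(trifluoromethyl)phenylsulfonyl]-1,3,2-diazaborolidine (1.2 equiv), Et3N, toluene/hexane, −78 °C then 4 °C; aq work-up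
Reagents that add atoms: none
Why: Enantioselective Ireland–Claisen rearrangement through a chiral boron ketene acetal; the chair transition state with the E-trisubstituted allyl unit and the face selection by the C2-symmetric controller should fix the methyl/vinyl quaternary carbon, while the adjacent CH centre is erased in step 9.

Step 7
Reactants: 11 the Claisen acid
Product: 12 tert-butyl (2R)-4-acetyl-5-[2-(tert-butyldimethylsilyloxy)ethyl]-2-ethynyl-2,5-dimethylhept-6-enoate (5S; C-4 of no consequence)
Conditions: MeLi (4 equiv), Et2O/THF, 0 °C to rt; then H2O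
Reagents that add atoms: methyllithium, [Li]C
Why: Addition of MeLi to the lithium carboxylate gives a gem-dialkoxide that releases the methyl ketone on hydrolysis; the alkyne C–H is only deprotonated and the tert-butyl ester on a quaternary carbon should be too hindered to react.

Step 8
Reactants: 12 the methyl ketone
Product: 13 3-[1-acetyl-3-(tert-butoxycarbonyl)-3-methylpent-4-ynyl]-3-methylpent-4-enoic acid (3S, 3'R; C-1' of no consequence)
Conditions: CrO3, aq H2SO4, acetone, 0 °C
Reagents that add atoms: chromium trioxide, O=[Cr](=O)=O; water, O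
Why: Jones oxidation; the acidic reagent cleaves the primary silyl ether in the flask and oxidises the alcohol to the acid, while olefin, alkyne, ketone and tert-butyl ester should survive the short exposure.

Step 9
Reactants: 13 the δ-keto acid
Product: 14 tert-butyl (R)-2-{[(S)-2,4-dimethyl-6-oxo-4-vinyl-5,6-dihydro-4H-pyran-3-yl]methyl}-2-methylbut-3-ynoate
Conditions: Ac2O, NaOAc, 110 °C
Reagents that add atoms: none
Why: Enol lactonisation of a δ-keto acid via the mixed anhydride; equilibrating conditions should favour the endocyclic, more substituted enol δ-lactone, which removes the CH stereocentre and locks the enol oxygen cis to the quaternary carbon.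

Step 10
Reactants: 14 the enol lactone; 15 methyl (R)-lactate
Product: 17 tert-butyl (2R,4Z)-2-ethynyl-4-{(3S)-1-[(2R)-1-methoxy-1-oxopropan-2-yloxy]-3-methyl-1-oxopent-4-en-3-yl}-2-methyl-5-(trifluoromethylsulfonyloxy)hex-4-enoate, via lithium enolate 16 (not isolated)
Conditions: 15, n-BuLi, THF, −78 °C; add 14, −78 °C; then PhNTf2, −78 to 0 °C; aq NH4Cl
Reagents that add atoms: N-phenylbis(trifluoromethanesulfonimide), O=S(=O)(N(c1ccccc1)S(=O)(=O)C(F)(F)F)C(F)(F)F; n-butyllithium, [Li]CCCC (lithium carried by 16 only)
Why: Acyl transfer from the enol ester to the lactate alkoxide (alkoxide cleavage of an enol ester to a regiodefined enolate) should release the tetrasubstituted lithium enolate with its ring-derived geometry, and O-triflation traps it as the Z alkenyl triflate; the lactate centre is not involved.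

Step 11
Reactants: 17 the triflate lactate ester
Product: 18 tert-butyl (2R,4Z)-2-ethynyl-4-{(2S)-2-[(5R)-4-hydroxy-5-methyl-2-oxo-2,5-dihydrofuran-3-yl]but-3-en-2-yl}-2-methyl-5-(trifluoromethylsulfonyloxy)hex-4-enoate
Conditions: LiN(SiMe3)2 (3 equiv), THF, −78 to 0 °C; aq HCl
Reagents that add atoms: none
Why: Dieckmann condensation of an α-acyloxy ester to the 3-substituted tetronic acid (ring D); the product is held as its tetronate anion, which should protect the lactate-derived centre from epimerisation.

Step 12
Reactants: 18 the tetronic acid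
Product: 19 tert-butyl ester of the ring B/ring D spiro compound (6-methylidene, alkenyl triflate and vinyl retained; configuration as in the SMILES)
Conditions: Ph3PAuNTf2 (5 mol %), CH2Cl2, 40 °C
Reagents that add atoms: none
Why: Gold-catalysed Conia-ene carbocyclisation (6-exo-dig) of the cyclic 1,3-dicarbonyl onto the π-activated terminal alkyne, with protodeauration giving the exocyclic methylene; attack on the planar tetronate anti to its ring methyl should set the spiro carbon of ring D.

Step 13
Reactants: 20 2-methylbut-3-yn-2-ol; 21 triethyl orthoacetate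
Product: 22 ethyl 5-methylhexa-3,4-dienoate
Conditions: EtCO2H (cat.), 140 °C, EtOH distilled off
Reagents that add atoms: none
Why: Johnson–Claisen rearrangement of the propargylic ketene acetal gives the β-allenic ester; no stereocentre.

Step 14
Reactants: 22 ethyl 5-methylhexa-3,4-dienoate
Product: 24 5-iodo-6,6-dimethyl-3,6-dihydro-2H-pyran-2-one, via lithium allenoate 23 (not isolated)
Conditions: LiOH, THF/H2O, 0 °C; then I2, NaHCO3, MeCN/H2O, 0 °C
Reagents that add atoms: lithium hydroxide, [Li+].[OH-]; iodine, II
Why: Saponification, then iodolactonisation of the 3,4-allenoic acid: iodonium on the central allene carbon and carboxylate attack at the dimethyl-substituted terminus (6-endo) should give the β,γ-unsaturated δ-lactone carrying the alkenyl iodide.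

Step 15
Reactants: 19 the ring B/ring D vinyl compound; 24 5-iodo-6,6-dimethyl-3,6-dihydro-2H-pyran-2-one
Product: 26 Heck precursor (ring B/ring D compound with CH2CH2 link to C5 of the 3,6-dihydropyranone), via B-alkyl-9-BBN 25 (not isolated)
Conditions: 9-BBN, THF, 0 °C to rt; then 24, PdCl2(dppf) (5 mol %), AsPh3, K3PO4 (powdered hydrate), DMF, rt
Reagents that add atoms: 9-borabicyclo[3.3.1]nonane, B1C2CCCC1CCC2 (boron carried by 25 only)
Why: Anti-Markovnikov hydroboration of the only unhindered olefin and B-alkyl Suzuki–Miyaura coupling; oxidative addition to the alkenyl iodide should be much faster at rt than to the hindered tetrasubstituted triflate.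

Step 16
Reactants: 26 Heck precursor
Product: 27 tert-butyl ester of penicianstinoid C
Conditions: Pd(OAc)2 (10 mol %), PPh3 (25 mol %), 1,2,2,6,6-pentamethylpiperidine, MeCN, 80 °C
Reagents that add atoms: none
Why: Oxidative addition of zerovalent palladium into the alkenyl C–OTf bond gives a cationic alkenylpalladium that adds syn across the C4=C5 olefin of ring C with carbon going to C5, and syn β-hydride elimination from C3 (the only β-hydrogens, C5 now being quaternary) releases the C3=C4 enoate and the catalyst. The closest known reaction type is the intramolecular Heck cyclisation of alkenyl triflates onto trisubstituted olefins that builds all-carbon quaternary spiro centres. Ring A is closed in the 6-exo-trig mode; the 7-endo alternative would place palladium on a fully substituted carbon and is disfavoured. The one new stereocentre, spiro C5, should be set by a chair-like transition state in which the ring-B carbon on the angular centre sits pseudo-equatorial and the angular methyl pseudo-axial, so that the Pd–C4 bond adds on the face remote from that methyl and the O–CMe2 arm ends cis to it, as in the target. The step needs regio- and chemoselectivity: the position of the ring A olefin is fixed by the stereodefined triflate, the exocyclic methylene cannot be reached without forming a bridgehead olefin, and the hindered amine base should be too weak to move the β,γ-olefin of ring C into conjugation before insertion.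

Step 17
Reactants: 27 tert-butyl ester of penicianstinoid C
Product: 28 penicianstinoid C
Conditions: CF3CO2H/CH2Cl2 (1:4), 0 °C
Reagents that add atoms: none
Why: Acidolysis of the tert-butyl ester with loss of isobutene; no base is used, so the epimerisable ring D methine and the base-labile furandione should be safe.

**Compound list**

1 | tert-butyl 2-methyl-3-oxobutanoate (racemic) | CC(=O)C(C)C(=O)OC(C)(C)C | starting material
2 | acrolein | C=CC=O | starting material
3 | tert-butyl (R)-2-acetyl-2-methyl-5-oxopentanoate | CC(=O)[C@](C)(C(=O)OC(C)(C)C)CCC=O | intermediate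
4 | (R)-4-acetyl-5-tert-butoxy-4-methyl-5-oxopentanoic acid | CC(=O)[C@](C)(C(=O)OC(C)(C)C)CCC(=O)O | intermediate
5 | lithium (R)-4-(tert-butoxycarbonyl)-4-methyl-5-(trifluoromethylsulfonyloxy)hex-5-enoate | C=C(OS(=O)(=O)C(F)(F)F)[C@](C)(C(=O)OC(C)(C)C)CCC(=O)O[Li] | intermediate (not isolated)
6 | (R)-4-(tert-butoxycarbonyl)-4-methylhex-5-ynoic acid | C#C[C@](C)(C(=O)OC(C)(C)C)CCC(=O)O | intermediate
7 | 4-(tert-butyldimethylsilyloxy)but-1-yne | C#CCCO[Si](C)(C)C(C)(C)C | starting material
8 | [(E)-4-(tert-butyldimethylsilyloxy)-2-methylbut-1-enyl]dimethylalane | C[Al](C)/C=C(\C)CCO[Si](C)(C)C(C)(C)C | intermediate (not isolated)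
9 | (E)-5-(tert-butyldimethylsilyloxy)-3-methylpent-2-en-1-ol | OC/C=C(\C)CCO[Si](C)(C)C(C)(C)C | intermediate
10 | 1-tert-butyl 5-[(E)-5-(tert-butyldimethylsilyloxy)-3-methylpent-2-enyl] (R)-2-ethynyl-2-methylpentanedioate | C#C[C@](C)(C(=O)OC(C)(C)C)CCC(=O)OC/C=C(\C)CCO[Si](C)(C)C(C)(C)C | intermediate
11 | 2-[(2R)-2-(tert-butoxycarbonyl)-2-methylbut-3-ynyl]-3-[2-(tert-butyldimethylsilyloxy)ethyl]-3-methylpent-4-enoic acid (3S; C-2 unassigned) | C=C[C@](C)(CCO[Si](C)(C)C(C)(C)C)C(C[C@](C)(C#C)C(=O)OC(C)(C)C)C(=O)O | intermediate
12 | tert-butyl (2R)-4-acetyl-5-[2-(tert-butyldimethylsilyloxy)ethyl]-2-ethynyl-2,5-dimethylhept-6-enoate (5S; C-4 unassigned) | C=C[C@](C)(CCO[Si](C)(C)C(C)(C)C)C(C[C@](C)(C#C)C(=O)OC(C)(C)C)C(C)=O | intermediate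
13 | 3-[1-acetyl-3-(tert-butoxycarbonyl)-3-methylpent-4-ynyl]-3-methylpent-4-enoic acid (3S, 3'R; C-1' unassigned) | C=C[C@](C)(CC(=O)O)C(C[C@](C)(C#C)C(=O)OC(C)(C)C)C(C)=O | intermediate
14 | tert-butyl (R)-2-{[(S)-2,4-dimethyl-6-oxo-4-vinyl-5,6-dihydro-4H-pyran-3-yl]methyl}-2-methylbut-3-ynoate | CC1=C(C[C@](C)(C#C)C(=O)OC(C)(C)C)[C@](C)(C=C)CC(=O)O1 | intermediate
15 | methyl (R)-lactate | C[C@@H](O)C(=O)OC | starting material
16 | lithium (Z)-enolate from opening of 14 by the lactate alkoxide | [Li]O/C(C)=C(\[C@](C)(C=C)CC(=O)O[C@H](C)C(=O)OC)C[C@](C)(C#C)C(=O)OC(C)(C)C | intermediate (not isolated)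
17 | tert-butyl (2R,4Z)-2-ethynyl-4-{(3S)-1-[(2R)-1-methoxy-1-oxopropan-2-yloxy]-3-methyl-1-oxopent-4-en-3-yl}-2-methyl-5-(trifluoromethylsulfonyloxy)hex-4-enoate | FC(F)(F)S(=O)(=O)O/C(C)=C(\[C@](C)(C=C)CC(=O)O[C@H](C)C(=O)OC)C[C@](C)(C#C)C(=O)OC(C)(C)C | intermediate
18 | tert-butyl (2R,4Z)-2-ethynyl-4-{(2S)-2-[(5R)-4-hydroxy-5-methyl-2-oxo-2,5-dihydrofuran-3-yl]but-3-en-2-yl}-2-methyl-5-(trifluoromethylsulfonyloxy)hex-4-enoate | FC(F)(F)S(=O)(=O)O/C(C)=C(\[C@](C)(C=C)C1=C(O)[C@@H](C)OC1=O)C[C@](C)(C#C)C(=O)OC(C)(C)C | intermediate
19 | ring B/ring D spiro compound: tert-butyl 3,6,9-trimethyl-10-methylidene-1,4-dioxo-7-[(Z)-1-(trifluoromethylsulfonyloxy)ethylidene]-6-vinyl-2-oxaspiro[4.5]decane-9-carboxylate, both ring B methyl groups and the lactone carbonyl of ring D cis | C=C1[C@](C)(C(=O)OC(C)(C)C)C/C(=C(\C)OS(=O)(=O)C(F)(F)F)[C@](C)(C=C)[C@@]12C(=O)O[C@H](C)C2=O | intermediate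
20 | 2-methylbut-3-yn-2-ol | CC(C)(O)C#C | starting material
21 | triethyl orthoacetate | CCOC(C)(OCC)OCC | starting material
22 | ethyl 5-methylhexa-3,4-dienoate | CCOC(=O)CC=C=C(C)C | intermediate
23 | lithium 5-methylhexa-3,4-dienoate | CC(C)=C=CCC(=O)O[Li] | intermediate (not isolated)
24 | 5-iodo-6,6-dimethyl-3,6-dihydro-2H-pyran-2-one | CC1(C)OC(=O)CC=C1I | intermediate
25 | B-alkyl-9-BBN adduct of 19 (boron on the terminal carbon of the former vinyl group) | C=C1[C@](C)(C(=O)OC(C)(C)C)C/C(=C(\C)OS(=O)(=O)C(F)(F)F)[C@](C)(CCB2C3CCCC2CCC3)[C@@]14C(=O)O[C@H](C)C4=O | intermediate (not isolated)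
26 | Heck precursor: 19 with the vinyl group replaced by 2-(6,6-dimethyl-2-oxo-3,6-dihydro-2H-pyran-5-yl)ethyl | C=C1[C@](C)(C(=O)OC(C)(C)C)C/C(=C(\C)OS(=O)(=O)C(F)(F)F)[C@](C)(CCC2=CCC(=O)OC2(C)C)[C@@]13C(=O)O[C@H](C)C3=O | intermediate
27 | tert-butyl ester of penicianstinoid C | C=C1[C@](C)(C(=O)OC(C)(C)C)CC2=C(C)[C@]3(C=CC(=O)OC3(C)C)CC[C@]2(C)[C@@]12C(=O)O[C@H](C)C2=O | intermediate
28 | penicianstinoid C | C=C1[C@](C)(C(=O)O)CC2=C(C)[C@]3(C=CC(=O)OC3(C)C)CC[C@]2(C)[C@@]12C(=O)O[C@H](C)C2=O | target

**Step count**

Total steps: 17. Longest linear sequence: 14 steps (steps 1, 2, 3, 5 to 12, 15, 16, 17).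

**Steps most likely to fail**

Step 16 (Heck closure of ring A). The double bond of ring C may migrate into conjugation with the lactone carbonyl before carbopalladation, which removes the olefin from the position needed for 6-exo closure, and facial discrimination at the spiro carbon may be poor. The fallback sets out from 26 and comes back at 27. The migration is made deliberate with DBU in CH2Cl2 to give the conjugated 5-H lactone isomer F1. F1 is then treated with Pd2(dba)3, P(t-Bu)3 and Cs2CO3 in toluene at 80 °C: the alkenylpalladium formed from the triflate is taken up by the lactone dienolate at its γ-carbon and reductive elimination forges the same C–C bond. This is a palladium-catalysed γ-alkenylation of a dienolate in place of an olefin insertion, with a different stereo-determining transition state.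

Step 12 (Conia-ene closure of ring B). Attack of the fully substituted tetronate carbon next to a quaternary centre may be slow enough for the activated alkyne to be consumed by side reactions, and the facial bias from the ring methyl may be insufficient. The fallback sets out from 18 and comes back at 19 and makes no new compound (F0). It is an oxidative free-radical cyclisation with Mn(OAc)3·2H2O in EtOH at 60 °C: the tetronate is oxidised to its carbon-centred radical, which adds 6-exo to the alkyne, and the alkenyl radical takes a hydrogen atom from the solvent.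

Step 15 (hydroboration and B-alkyl coupling). The alkylborane may transmetalate onto palladium that has inserted into the neighbouring triflate of the same molecule (cyclopentene closure), and the base may open ring D or move the ring C olefin. The fallback sets out from 19 and comes back at 26. Hydroboration with 9-BBN as before, but with NaBO3 oxidative work-up, gives the primary alcohol F2. I2, PPh3 and imidazole convert it into the primary iodide F3. A nickel-catalysed reductive cross-electrophile coupling of F3 with 24 (NiCl2(dme), 4,4'-di-tert-butyl-2,2'-bipyridine, Mn, DMA, rt) then joins the sp3 and sp2 carbons without base and without a preformed organometallic.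

**Further compounds**

F1 | step 16 | conjugated isomer of 26 (6,6-dimethyl-2-oxo-5,6-dihydro-2H-pyran-5-yl, C5–H, configuration at C5 immaterial) | C=C1[C@](C)(C(=O)OC(C)(C)C)C/C(=C(\C)OS(=O)(=O)C(F)(F)F)[C@](C)(CCC2C=CC(=O)OC2(C)C)[C@@]13C(=O)O[C@H](C)C3=O
F0 | step 12 | none | none
F2 | step 15 | primary alcohol from hydroboration–oxidation of 19 | C=C1[C@](C)(C(=O)OC(C)(C)C)C/C(=C(\C)OS(=O)(=O)C(F)(F)F)[C@](C)(CCO)[C@@]12C(=O)O[C@H](C)C2=O
F3 | step 15 | primary iodide from F2 | C=C1[C@](C)(C(=O)OC(C)(C)C)C/C(=C(\C)OS(=O)(=O)C(F)(F)F)[C@](C)(CCI)[C@@]12C(=O)O[C@H](C)C2=O
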